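**Retrosynthetic overview**
- Ring B is closed last: the C1–C8 bond forms by a cation–enol cyclization of a dearomatized acylphloroglucinol whose C5 already carries geranyl and a chiral isopropenyl side chain (C6–C8 with the C7 geranyl); the catechol is unmasked in the same pot.
- Ring A is the phloroglucinol ring itself: its aromaticity is broken in the key step, a catalyst-controlled dearomative geranylation at C5 of a fully substituted maclurin-derived arene, which sets the C5 quaternary centre.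
- Prenyl-bearing and geranyl-bearing ring carbons cannot be told apart in a dearomative alkylation, so the future C1 is held by a formyl group until C5 is quaternary and is then exchanged for prenyl.
- The arene comes from phloroglucinol and 3,4-dihydroxybenzonitrile (Hoesch), then catechol ketal, formylation and C-alkylation with the side-chain triflate.
- The side chain comes from an Evans deconjugative alkylation of a senecioyl imide with geranyl bromide, which sets C7.

Assumption: each triketone is drawn as one of its equilibrating enol tautomers, and stereodescriptors in names refer to the tautomer given in the SMILES.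

Step 1
Reactants: 1 (4S)-4-benzyl-1,3-oxazolidin-2-one; 2 3-methylbut-2-enoyl chloride
Product: 3 (4S)-4-benzyl-3-(3-methylbut-2-enoyl)-1,3-oxazolidin-2-one
Conditions: n-BuLi, THF, −78 °C; then 2, −78 to 0 °C
Reagents that add atoms: none
Why: N-acylation of the lithiated Evans oxazolidinone by the acid chloride (imide formation); no new stereocentre.

Step 2
Reactants: 3 (4S)-4-benzyl-3-(3-methylbut-2-enoyl)-1,3-oxazolidin-2-one; 4 geranyl bromide [(2E)-1-bromo-3,7-dimethylocta-2,6-diene]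
Product: 5 (4S)-4-benzyl-3-[(2S,4E)-5,9-dimethyl-2-(prop-1-en-2-yl)deca-4,8-dienoyl]-1,3-oxazolidin-2-one
Conditions: NaN(SiMe3)2, THF, −78 °C; then 4, −78 to −40 °C
Reagents that add atoms: none
Why: Evans asymmetric alkylation: the chelated Z sodium dienolate reacts at its α-carbon (deconjugative alkylation) with the allylic bromide on the face away from the benzyl group, setting the (2S) centre that becomes C7 (7R) of the target.

Step 3
Reactants: 5 (4S)-4-benzyl-3-[(2S,4E)-5,9-dimethyl-2-(prop-1-en-2-yl)deca-4,8-dienoyl]-1,3-oxazolidin-2-one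
Product: 6 (2S,4E)-5,9-dimethyl-2-(prop-1-en-2-yl)deca-4,8-dien-1-ol
Conditions: LiBH4, H2O (1 equiv), Et2O, 0 °C
Reagents that add atoms: none
Why: Reductive cleavage of the imide by borohydride gives the primary alcohol and returns the auxiliary; the β,γ-unsaturated α-centre is not epimerised under these non-basic conditions.

Step 4
Reactants: 7 phloroglucinol (benzene-1,3,5-triol); 8 3,4-dihydroxybenzonitrile
Product: 10 maclurin [(3,4-dihydroxyphenyl)(2,4,6-trihydroxyphenyl)methanone], via ketiminium chloride 9 (not isolated)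
Conditions: ZnCl2, HCl (g), Et2O, 0 °C; then H2O, 100 °C
Reagents that add atoms: water O
Why: Houben–Hoesch acylation: the HCl/ZnCl2-activated nitrile attacks the electron-rich arene once, because the ketiminium salt deactivates the ring, and hydrolysis gives the benzophenone.

Step 5
Reactants: 10 maclurin
Product: 11 (2,2-diphenyl-1,3-benzodioxol-5-yl)(2,4,6-trihydroxyphenyl)methanone
Conditions: Ph2CCl2, Ph2O, 175 °C
Reagents that add atoms: dichlorodiphenylmethane ClC(Cl)(c1ccccc1)c1ccccc1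
Why: Diphenylmethylene ketal formation: only the catechol can close a five-membered cyclic ketal, so the three phloroglucinol hydroxyls stay free for the later anion chemistry.

Step 6
Reactants: 11 (2,2-diphenyl-1,3-benzodioxol-5-yl)(2,4,6-trihydroxyphenyl)methanone
Product: 13 3-(2,2-diphenyl-1,3-benzodioxole-5-carbonyl)-2,4,6-trihydroxybenzaldehyde, via aryl iminium chloride 12 (not isolated)
Conditions: POCl3, DMF, EtOAc, 0 to 23 °C; then H2O, 60 °C
Reagents that add atoms: N,N-dimethylformamide CN(C)C=O; water O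
Why: Vilsmeier–Haack formylation of one of the two equivalent free ring positions; the formyl group occupies the future C1 so that later C–C bond formation can only occur at the future C5.

Step 7
Reactants: 13 3-(2,2-diphenyl-1,3-benzodioxole-5-carbonyl)-2,4,6-trihydroxybenzaldehyde; 6 (2S,4E)-5,9-dimethyl-2-(prop-1-en-2-yl)deca-4,8-dien-1-ol
Product: 15 3-(2,2-diphenyl-1,3-benzodioxole-5-carbonyl)-5-[(2R,4E)-5,9-dimethyl-2-(prop-1-en-2-yl)deca-4,8-dien-1-yl]-2,4,6-trihydroxybenzaldehyde, via side-chain triflate 14 (not isolated)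
Conditions: 6, Tf2O, 2,6-lutidine, CH2Cl2, −78 °C; then added to 13 + LiN(SiMe3)2 (3.1 equiv), THF, −78 to 0 °C
Reagents that add atoms: none
Why: SN2 C-alkylation of the lithium trianion of 13 at its only free ring carbon by the primary triflate (the CIP label of the side-chain centre changes from S to R without any change in geometry).

Step 8
Reactants: 15 3-(2,2-diphenyl-1,3-benzodioxole-5-carbonyl)-5-[(2R,4E)-5,9-dimethyl-2-(prop-1-en-2-yl)deca-4,8-dien-1-yl]-2,4,6-trihydroxybenzaldehyde; 16 geranyl acetate [(2E)-3,7-dimethylocta-2,6-dien-1-yl acetate]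
Product: 17 (6R)-4-(2,2-diphenyl-1,3-benzodioxole-5-carbonyl)-6-[(2R,4E)-5,9-dimethyl-2-(prop-1-en-2-yl)deca-4,8-dien-1-yl]-6-[(2E)-3,7-dimethylocta-2,6-dien-1-yl]-2-formyl-3,5-dihydroxycyclohexa-2,4-dien-1-one
Conditions: Pd2(dba)3·CHCl3 (2.5 mol %), N,N'-[(1R,2R)-cyclohexane-1,2-diyl]bis[2-(diphenylphosphanyl)benzamide] (the (R,R)-DACH-phenyl Trost ligand, 7.5 mol %), Et3N, CH2Cl2, 0 to 23 °C
Reagents that add atoms: none
Why: Proposed new method: a ligand-controlled dearomative Tsuji–Trost geranylation in which the ammonium phenoxide of 15 attacks the linear terminus of the π-geranyl complex of palladium from outside the metal, at the only nucleophilic ring carbon (the formyl- and aroyl-bearing carbons are vinylogous-acid carbons and O-allylation is reversible under zerovalent palladium), so that the ligand pocket selects the arene face and sets the quaternary centre (6R, the future C5) while the E geometry is kept; the closest known reaction types are palladium-catalysed asymmetric allylic dearomatization of naphthols and acylphloroglucinols and Trost asymmetric prenylation, and the sense of induction is assigned by analogy (the (S,S) ligand would be used if it proves opposite).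

Step 9
Reactants: 17 (6R)-4-aroyl-6-geranyl-2-formyl-3,5-dihydroxy-6-[(2R,4E)-side chain]cyclohexa-2,4-dien-1-one (as named in step 8); 18 prenyl bromide (1-bromo-3-methylbut-2-ene)
Product: 20 (6R)-4-(2,2-diphenyl-1,3-benzodioxole-5-carbonyl)-6-[(2R,4E)-5,9-dimethyl-2-(prop-1-en-2-yl)deca-4,8-dien-1-yl]-6-[(2E)-3,7-dimethylocta-2,6-dien-1-yl]-3,5-dihydroxy-2-(3-methylbut-2-en-1-yl)cyclohexa-2,4-dien-1-one, via deformylated trione 19 (not isolated)
Conditions: NaOH (1 M aq., 3 equiv), MeOH, 40 °C; then 18 (1.1 equiv), 0 °C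
Reagents that add atoms: none
Why: Retro-Claisen deformylation by hydroxide frees the ring carbon between two carbonyls, and its enolate is C-prenylated in the same pot (SN2 alkylation of a cyclic 1,3-diketone); no stereocentre is formed or touched.

Step 10
Reactants: 20 (6R)-4-aroyl-6-geranyl-3,5-dihydroxy-2-prenyl-6-[(2R,4E)-side chain]cyclohexa-2,4-dien-1-one (as named in step 9)
Product: 22 target, (1R,5R,7R)-3-(3,4-dihydroxybenzoyl)-5,7-bis[(2E)-3,7-dimethylocta-2,6-dien-1-yl]-4-hydroxy-8,8-dimethyl-1-(3-methylbut-2-en-1-yl)bicyclo[3.3.1]non-3-ene-2,9-dione, via cyclized ketal 21 (not isolated)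
Conditions: HCO2H (98 %), 23 °C; then H2O (10 vol %), 40 °C
Reagents that add atoms: none
Why: Biomimetic cation–enol (Prins-type) cyclization: formic acid protonates the isopropenyl group and the tertiary C8 cation is trapped by the prenyl-bearing enol carbon, which can only close cis to the tether and so fixes C1 (1R) and turns the preset C5/C7 relationship into the 7-endo bicycle; aqueous acid then hydrolyses the diphenylmethylene ketal.

**Compound list**

1 | (4S)-4-benzyl-1,3-oxazolidin-2-one | O=C1N[C@@H](Cc2ccccc2)CO1 | starting material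
2 | 3-methylbut-2-enoyl chloride | CC(C)=CC(Cl)=O | starting material
3 | (4S)-4-benzyl-3-(3-methylbut-2-enoyl)-1,3-oxazolidin-2-one | CC(C)=CC(=O)N1C(=O)OC[C@@H]1Cc1ccccc1 | intermediate
4 | geranyl bromide, (2E)-1-bromo-3,7-dimethylocta-2,6-diene | CC(C)=CCC/C(C)=C/CBr | starting material
5 | (4S)-4-benzyl-3-[(2S,4E)-5,9-dimethyl-2-(prop-1-en-2-yl)deca-4,8-dienoyl]-1,3-oxazolidin-2-one | CC(C)=CCC/C(C)=C/C[C@@H](C(C)=C)C(=O)N1C(=O)OC[C@@H]1Cc1ccccc1 | intermediate
6 | (2S,4E)-5,9-dimethyl-2-(prop-1-en-2-yl)deca-4,8-dien-1-ol | CC(C)=CCC/C(C)=C/C[C@@H](C(C)=C)CO | intermediate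
7 | phloroglucinol | Oc1cc(O)cc(O)c1 | starting material
8 | 3,4-dihydroxybenzonitrile | N#Cc1ccc(O)c(O)c1 | starting material
9 | (3,4-dihydroxyphenyl)(2,4,6-trihydroxyphenyl)methaniminium chloride | [NH2+]=C(c1ccc(O)c(O)c1)c1c(O)cc(O)cc1O.[Cl-] | intermediate
10 | maclurin, (3,4-dihydroxyphenyl)(2,4,6-trihydroxyphenyl)methanone | O=C(c1ccc(O)c(O)c1)c1c(O)cc(O)cc1O | intermediate
11 | (2,2-diphenyl-1,3-benzodioxol-5-yl)(2,4,6-trihydroxyphenyl)methanone | O=C(c1ccc2OC(c3ccccc3)(c3ccccc3)Oc2c1)c1c(O)cc(O)cc1O | intermediate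
12 | N-{[3-(2,2-diphenyl-1,3-benzodioxole-5-carbonyl)-2,4,6-trihydroxyphenyl]methylidene}-N-methylmethanaminium chloride | C[N+](C)=Cc1c(O)cc(O)c(C(=O)c2ccc3OC(c4ccccc4)(c4ccccc4)Oc3c2)c1O.[Cl-] | intermediate
13 | 3-(2,2-diphenyl-1,3-benzodioxole-5-carbonyl)-2,4,6-trihydroxybenzaldehyde | O=Cc1c(O)cc(O)c(C(=O)c2ccc3OC(c4ccccc4)(c4ccccc4)Oc3c2)c1O | intermediate
14 | (2S,4E)-5,9-dimethyl-2-(prop-1-en-2-yl)deca-4,8-dien-1-yl trifluoromethanesulfonate | CC(C)=CCC/C(C)=C/C[C@@H](C(C)=C)COS(=O)(=O)C(F)(F)F | intermediate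
15 | 3-(2,2-diphenyl-1,3-benzodioxole-5-carbonyl)-5-[(2R,4E)-5,9-dimethyl-2-(prop-1-en-2-yl)deca-4,8-dien-1-yl]-2,4,6-trihydroxybenzaldehyde | CC(C)=CCC/C(C)=C/C[C@@H](C(C)=C)Cc1c(O)c(C=O)c(O)c(C(=O)c2ccc3OC(c4ccccc4)(c4ccccc4)Oc3c2)c1O | intermediate
16 | geranyl acetate, (2E)-3,7-dimethylocta-2,6-dien-1-yl acetate | CC(=O)OC/C=C(\C)CCC=C(C)C | starting material
17 | (6R)-4-(2,2-diphenyl-1,3-benzodioxole-5-carbonyl)-6-[(2R,4E)-5,9-dimethyl-2-(prop-1-en-2-yl)deca-4,8-dien-1-yl]-6-[(2E)-3,7-dimethylocta-2,6-dien-1-yl]-2-formyl-3,5-dihydroxycyclohexa-2,4-dien-1-one | CC(C)=CCC/C(C)=C/C[C@@H](C(C)=C)C[C@@]1(C/C=C(\C)CCC=C(C)C)C(=O)C(C=O)=C(O)C(C(=O)c2ccc3OC(c4ccccc4)(c4ccccc4)Oc3c2)=C1O | intermediate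
18 | prenyl bromide, 1-bromo-3-methylbut-2-ene | CC(C)=CCBr | starting material
19 | (6R)-4-(2,2-diphenyl-1,3-benzodioxole-5-carbonyl)-6-[(2R,4E)-5,9-dimethyl-2-(prop-1-en-2-yl)deca-4,8-dien-1-yl]-6-[(2E)-3,7-dimethylocta-2,6-dien-1-yl]-3,5-dihydroxycyclohexa-2,4-dien-1-one | CC(C)=CCC/C(C)=C/C[C@@H](C(C)=C)C[C@@]1(C/C=C(\C)CCC=C(C)C)C(=O)C=C(O)C(C(=O)c2ccc3OC(c4ccccc4)(c4ccccc4)Oc3c2)=C1O | intermediate
20 | (6R)-4-(2,2-diphenyl-1,3-benzodioxole-5-carbonyl)-6-[(2R,4E)-5,9-dimethyl-2-(prop-1-en-2-yl)deca-4,8-dien-1-yl]-6-[(2E)-3,7-dimethylocta-2,6-dien-1-yl]-3,5-dihydroxy-2-(3-methylbut-2-en-1-yl)cyclohexa-2,4-dien-1-one | CC(C)=CCC/C(C)=C/C[C@@H](C(C)=C)C[C@@]1(C/C=C(\C)CCC=C(C)C)C(=O)C(CC=C(C)C)=C(O)C(C(=O)c2ccc3OC(c4ccccc4)(c4ccccc4)Oc3c2)=C1O | intermediate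
21 | (1R,5R,7R)-3-(2,2-diphenyl-1,3-benzodioxole-5-carbonyl)-5,7-bis[(2E)-3,7-dimethylocta-2,6-dien-1-yl]-4-hydroxy-8,8-dimethyl-1-(3-methylbut-2-en-1-yl)bicyclo[3.3.1]non-3-ene-2,9-dione | CC(C)=CCC/C(C)=C/C[C@@H]1C[C@@]2(C/C=C(\C)CCC=C(C)C)C(=O)[C@](CC=C(C)C)(C(=O)C(C(=O)c3ccc4OC(c5ccccc5)(c5ccccc5)Oc4c3)=C2O)C1(C)C | intermediate
22 | (1R,5R,7R)-3-(3,4-dihydroxybenzoyl)-5,7-bis[(2E)-3,7-dimethylocta-2,6-dien-1-yl]-4-hydroxy-8,8-dimethyl-1-(3-methylbut-2-en-1-yl)bicyclo[3.3.1]non-3-ene-2,9-dione | CC(C)=CCC/C(C)=C/C[C@@H]1C[C@@]2(C/C=C(\C)CCC=C(C)C)C(=O)[C@](CC=C(C)C)(C(=O)C(C(=O)c3ccc(O)c(O)c3)=C2O)C1(C)C | target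

**Step count and risks**

Total step count: 10. Longest linear sequence: 7 steps (steps 4 to 10, phloroglucinol to target; the side-chain branch, steps 1, 2, 3, 7, 8, 9, 10, is also 7).

Three steps most likely to fail:

1. Step 8 (dearomative geranylation). The risks are insufficient facial control by the ligand at a crowded quaternary centre, and loss of configuration if the C-allylation proves reversible. The fallback sets out from 13 and reverses the order of the two C5 substituents, giving up catalyst control. Alkylation of 13 at its free ring carbon with geranyl bromide 4 (aq. KOH, 0 °C) gives 3-(2,2-diphenyl-1,3-benzodioxole-5-carbonyl)-5-[(2E)-3,7-dimethylocta-2,6-dien-1-yl]-2,4,6-trihydroxybenzaldehyde F1. Its lithium trianion is then alkylated at the geranyl-bearing carbon, the only alkyl-bearing one, with triflate 14. This gives 17 together with its (6S) epimer F2 in roughly equal amounts, which are separated by chromatography. The fallback comes back to the route at 17.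

2. Step 10 (cyclization and ketal hydrolysis). The 7-endo product needs a boat-like transition state, and formic acid may instead give O-cyclized pyrans, cyclize a geranyl chain, or fail to cleave the ketal cleanly. The fallback sets out from 20 and separates the events, using an enol ether as the nucleophile. Excess TMSCHN2 (MeOH/toluene) gives the bis(methyl enol ether) (6R)-4-(2,2-diphenyl-1,3-benzodioxole-5-carbonyl)-6-geranyl-3,5-dimethoxy-2-prenyl-6-[(2R,4E)-side chain]cyclohexa-2,4-dien-1-one F3, which cannot O-cyclize. Formic acid cyclization through the C2 enol ether, with loss of that methyl group, gives the 4-O-methyl ether of the bicyclic ketal F4. LiCl in DMSO at 120 °C removes the remaining methyl group and the fallback comes back to the route at 21, whose ketal is then hydrolysed as in step 10.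

3. Step 7 (C-alkylation with the triflate). The trianion of the doubly acylated arene 13 is a weak carbon nucleophile and O-alkylation may win. The fallback sets out from 11, whose trianion is more nucleophilic, and installs the formyl group afterwards. Alkylation of 11 (used in excess) with triflate 14 and LiN(SiMe3)2 gives the mono-C-alkylated ketone (2,2-diphenyl-1,3-benzodioxol-5-yl){3-[(2R,4E)-5,9-dimethyl-2-(prop-1-en-2-yl)deca-4,8-dien-1-yl]-2,4,6-trihydroxyphenyl}methanone F5. Vilsmeier formylation of its last free ring carbon (POCl3, DMF, 0 °C) proceeds through the aryl iminium chloride F6, and hydrolysis comes back to the route at 15.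

Further compounds
F1 | step 8 | 3-(2,2-diphenyl-1,3-benzodioxole-5-carbonyl)-5-[(2E)-3,7-dimethylocta-2,6-dien-1-yl]-2,4,6-trihydroxybenzaldehyde | O=Cc1c(O)c(C/C=C(\C)CCC=C(C)C)c(O)c(C(=O)c2ccc3OC(c4ccccc4)(c4ccccc4)Oc3c2)c1O
F2 | step 8 | (6S)-4-(2,2-diphenyl-1,3-benzodioxole-5-carbonyl)-6-[(2R,4E)-5,9-dimethyl-2-(prop-1-en-2-yl)deca-4,8-dien-1-yl]-6-[(2E)-3,7-dimethylocta-2,6-dien-1-yl]-2-formyl-3,5-dihydroxycyclohexa-2,4-dien-1-one | CC(C)=CCC/C(C)=C/C[C@@H](C(C)=C)C[C@]1(C/C=C(\C)CCC=C(C)C)C(=O)C(C=O)=C(O)C(C(=O)c2ccc3OC(c4ccccc4)(c4ccccc4)Oc3c2)=C1O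
F3 | step 10 | (6R)-4-(2,2-diphenyl-1,3-benzodioxole-5-carbonyl)-6-[(2R,4E)-5,9-dimethyl-2-(prop-1-en-2-yl)deca-4,8-dien-1-yl]-6-[(2E)-3,7-dimethylocta-2,6-dien-1-yl]-3,5-dimethoxy-2-(3-methylbut-2-en-1-yl)cyclohexa-2,4-dien-1-one | CC(C)=CCC/C(C)=C/C[C@@H](C(C)=C)C[C@@]1(C/C=C(\C)CCC=C(C)C)C(=O)C(CC=C(C)C)=C(OC)C(C(=O)c2ccc3OC(c4ccccc4)(c4ccccc4)Oc3c2)=C1OC
F4 | step 10 | (1R,5R,7R)-3-(2,2-diphenyl-1,3-benzodioxole-5-carbonyl)-5,7-bis[(2E)-3,7-dimethylocta-2,6-dien-1-yl]-4-methoxy-8,8-dimethyl-1-(3-methylbut-2-en-1-yl)bicyclo[3.3.1]non-3-ene-2,9-dione | CC(C)=CCC/C(C)=C/C[C@@H]1C[C@@]2(C/C=C(\C)CCC=C(C)C)C(=O)[C@](CC=C(C)C)(C(=O)C(C(=O)c3ccc4OC(c5ccccc5)(c5ccccc5)Oc4c3)=C2OC)C1(C)C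
F5 | step 7 | (2,2-diphenyl-1,3-benzodioxol-5-yl){3-[(2R,4E)-5,9-dimethyl-2-(prop-1-en-2-yl)deca-4,8-dien-1-yl]-2,4,6-trihydroxyphenyl}methanone | CC(C)=CCC/C(C)=C/C[C@@H](C(C)=C)Cc1c(O)cc(O)c(C(=O)c2ccc3OC(c4ccccc4)(c4ccccc4)Oc3c2)c1O
F6 | step 7 | N-{[3-(2,2-diphenyl-1,3-benzodioxole-5-carbonyl)-5-[(2R,4E)-5,9-dimethyl-2-(prop-1-en-2-yl)deca-4,8-dien-1-yl]-2,4,6-trihydroxyphenyl]methylidene}-N-methylmethanaminium chloride | CC(C)=CCC/C(C)=C/C[C@@H](C(C)=C)Cc1c(O)c(C=[N+](C)C)c(O)c(C(=O)c2ccc3OC(c4ccccc4)(c4ccccc4)Oc3c2)c1O.[Cl-]
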